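**Plan**

- Numbering: chroman O1, C2–C8a; side chain C1' (on C2) to C12'; ring A is the benzene ring, ring B the dihydropyran ring.
- Retrosynthesis: the C9'–O bond is traced back to a C9'–B bond, then C8'–C9' and C10'–C11' are cut in one three-component conjunctive coupling. Further back the chain is cut at C5'–C6' (propargylation) and ring B at O1–C8a (aryl etherification) and C4–C4a (B-alkyl Suzuki–Miyaura coupling).
- Enabling feature: the C9' carbinol lies between C8', an sp2 carbon of the C7'=C8' alkene, and the C10' methylene that leads to the C11'=C12' alkene. C9'–C10' therefore maps onto a vinylboron unit, C8' onto a migrating alkenyl group and C11' onto an alkenyl electrophile; rings A and B are spectators.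
- Forward order: ring A is bought; C4–C4a is made, then ring B closes by C–O coupling (the only ring formed). The chain then grows from C4' out to C8', and C9'–C12' are added in the key step.
- Stereochemistry: C2 comes unchanged from (R)-linalool; 3'E from E-selective allylic oxidation; 7'E from syn hydrozirconation; C9' (R) from the chiral ligand in the metallate shift, kept through the stereoretentive C–B oxidation.

Key step: step 13

Assumption: the (Sp,Sp) enantiomer of the MandyPhos ligand is taken to deliver the 9'R boronate (if the sense of induction is the opposite, the mirror-image ligand is used with nothing else changed), and (R)-linalool is used in enantiopure form.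

**Route**

Step 1
Reactants: 1 3-bromo-5-methylphenol
Product: 2 (3-bromo-5-methylphenoxy)triisopropylsilane
Conditions: TIPSCl, imidazole, DMF, rt
Reagents that add atoms: triisopropylsilyl chloride, CC(C)[Si](Cl)(C(C)C)C(C)C
Why: Imidazole-promoted silylation of the phenol; the bulky triisopropylsilyl ether is chosen because it should withstand the aqueous base, carbonate/methanol and organolithium steps ahead better than a smaller silyl group.

Step 2
Reactants: 2 (3-bromo-5-methylphenoxy)triisopropylsilane
Product: 3 (3-iodo-5-methylphenoxy)triisopropylsilane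
Conditions: NaI (2 equiv), CuI (5 mol%), trans-N,N'-dimethylcyclohexane-1,2-diamine (10 mol%), 1,4-dioxane, 110 °C
Reagents that add atoms: sodium iodide, [Na+].[I-]
Why: Copper-catalysed aromatic Finkelstein reaction, driven by precipitation of NaBr, turns the bromide into the iodide so that the later C–C coupling site differs in reactivity from the second halogen.

Step 3
Reactants: 3 (3-iodo-5-methylphenoxy)triisopropylsilane
Product: 4 (4-bromo-3-iodo-5-methylphenoxy)triisopropylsilane
Conditions: NBS, MeCN, 0 °C to rt, dark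
Reagents that add atoms: N-bromosuccinimide, O=C1CCC(=O)N1Br
Why: Electrophilic aromatic bromination with NBS in acetonitrile should go para to the silyloxy group, whose bulk shields both ortho positions, placing bromine on the future C8a between iodine and methyl.

Step 4
Reactants: 5 (R)-linalool; 4 (4-bromo-3-iodo-5-methylphenoxy)triisopropylsilane
Product: 7 (3R)-1-[2-bromo-3-methyl-5-(triisopropylsilyloxy)phenyl]-3,7-dimethyloct-6-en-3-ol, via B-alkyl-9-BBN adduct 6 (not isolated)
Conditions: 5, 9-BBN (9-borabicyclo[3.3.1]nonane, 1.3 equiv), THF, 0 °C to rt; then 4, PdCl2(dppf) (dppf = 1,1'-bis(diphenylphosphino)ferrocene, 5 mol%), K3PO4 (3 M aq), DMF, rt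
Reagents that add atoms: none
Why: 9-BBN adds anti-Markovnikov to the monosubstituted vinyl group only, and the B-alkyl Suzuki–Miyaura coupling should occur at C–I far faster than at the hindered C–Br bond, forming C4–C4a without touching the carbinol stereocentre.

Step 5
Reactants: 7 (3R)-1-[2-bromo-3-methyl-5-(triisopropylsilyloxy)phenyl]-3,7-dimethyloct-6-en-3-ol
Product: 8 triisopropyl{[(2R)-2,8-dimethyl-2-(4-methylpent-3-en-1-yl)chroman-6-yl]oxy}silane
Conditions: Pd(OAc)2 (3 mol%), 2-(di-tert-butylphosphino)-1,1'-binaphthyl (4 mol%), Cs2CO3, toluene, 80 °C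
Reagents that add atoms: none
Why: Intramolecular Buchwald–Hartwig-type C–O coupling closes ring B through O1–C8a; the tertiary alkoxide cannot undergo β-hydride elimination, and since no bond to C2 is broken the linalool configuration is kept.

Step 6
Reactants: 8 triisopropyl{[(2R)-2,8-dimethyl-2-(4-methylpent-3-en-1-yl)chroman-6-yl]oxy}silane
Product: 9 (2E)-5-[(2R)-2,8-dimethyl-6-(triisopropylsilyloxy)chroman-2-yl]-2-methylpent-2-en-1-ol
Conditions: SeO2 (0.5 equiv), t-BuOOH (2 equiv), salicylic acid (10 mol%), CH2Cl2, 0 °C to rt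
Reagents that add atoms: selenium dioxide, O=[Se]=O; tert-butyl hydroperoxide, CC(C)(C)OO
Why: Riley allylic oxidation (ene reaction, then [2,3]-sigmatropic shift) on the only alkene present attacks the methyl group trans to the chain and should give the E allylic alcohol.

Step 7
Reactants: 9 (2E)-5-[(2R)-2,8-dimethyl-6-(triisopropylsilyloxy)chroman-2-yl]-2-methylpent-2-en-1-ol
Product: 10 {[(2R)-2-[(3E)-5-bromo-4-methylpent-3-en-1-yl]-2,8-dimethylchroman-6-yl]oxy}triisopropylsilane
Conditions: CBr4, PPh3, CH2Cl2, 0 °C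
Reagents that add atoms: carbon tetrabromide, BrC(Br)(Br)Br
Why: The Appel reaction converts the primary allylic alcohol into the bromide by SN2 displacement of the oxyphosphonium group, which at low temperature should leave the alkene position and E geometry unchanged.

Step 8
Reactants: 10 {[(2R)-2-[(3E)-5-bromo-4-methylpent-3-en-1-yl]-2,8-dimethylchroman-6-yl]oxy}triisopropylsilane; 11 1-(trimethylsilyl)propyne
Product: 13 triisopropyl{[(2R)-2,8-dimethyl-2-[(3E)-4-methyl-8-(trimethylsilyl)oct-3-en-7-yn-1-yl]chroman-6-yl]oxy}silane, via lithiated 1-(trimethylsilyl)propyne 12 (not isolated)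
Conditions: 11, n-BuLi, THF, −20 °C; then 10, −78 °C to −20 °C
Reagents that add atoms: none
Why: Lithiated 1-(trimethylsilyl)propyne alkylates primary allylic bromides by SN2 at its propargylic carbon (the silyl group suppresses allenyl products), forming C5'–C6'.

Step 9
Reactants: 13 triisopropyl{[(2R)-2,8-dimethyl-2-[(3E)-4-methyl-8-(trimethylsilyl)oct-3-en-7-yn-1-yl]chroman-6-yl]oxy}silane
Product: 14 triisopropyl{[(2R)-2,8-dimethyl-2-[(3E)-4-methyloct-3-en-7-yn-1-yl]chroman-6-yl]oxy}silane
Conditions: K2CO3, MeOH/THF, rt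
Reagents that add atoms: none
Why: Base-catalysed methanolysis of the alkynyl C–Si bond frees the terminal alkyne, while the hindered aryl triisopropylsilyl ether is expected to survive these mild conditions.

Step 10
Reactants: 14 triisopropyl{[(2R)-2,8-dimethyl-2-[(3E)-4-methyloct-3-en-7-yn-1-yl]chroman-6-yl]oxy}silane
Product: 16 triisopropyl{[(2R)-2,8-dimethyl-2-[(3E)-4-methylnon-3-en-7-yn-1-yl]chroman-6-yl]oxy}silane, via lithium acetylide 15 (not isolated)
Conditions: n-BuLi, THF, −78 °C; then MeI, −78 °C to rt
Reagents that add atoms: iodomethane, CI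
Why: Deprotonation of the terminal alkyne and SN2 methylation of the lithium acetylide installs the C8' methyl group.

Step 11
Reactants: 16 triisopropyl{[(2R)-2,8-dimethyl-2-[(3E)-4-methylnon-3-en-7-yn-1-yl]chroman-6-yl]oxy}silane
Product: 18 {[(2R)-2-[(3E,7E)-8-iodo-4-methylnona-3,7-dien-1-yl]-2,8-dimethylchroman-6-yl]oxy}triisopropylsilane (fragment 1), via alkenylzirconocene chloride 17 (not isolated)
Conditions: Cp2Zr(H)Cl (2.5 equiv), THF, 50 °C; then I2, THF, 0 °C
Reagents that add atoms: iodine, II
Why: Syn hydrozirconation with excess Cp2Zr(H)Cl under equilibrating conditions places zirconium on the less hindered, methyl-bearing alkyne carbon C8', and iodinolysis with retention gives the (E)-2-iodoalkene; the trisubstituted C3'=C4' alkene reacts far more slowly.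

Step 12
Reactants: 19 isobutyraldehyde
Product: 20 2-methylprop-1-en-1-yl trifluoromethanesulfonate (fragment 3)
Conditions: Tf2O, 2,6-di-tert-butyl-4-methylpyridine, CH2Cl2, 0 °C to rt
Reagents that add atoms: trifluoromethanesulfonic anhydride, O=S(=O)(OS(=O)(=O)C(F)(F)F)C(F)(F)F
Why: O-triflation of the enolisable aldehyde and loss of the α-proton to a hindered, non-nucleophilic pyridine base is the standard route to simple alkenyl triflates.

Step 13
Reactants: 18 {[(2R)-2-[(3E,7E)-8-iodo-4-methylnona-3,7-dien-1-yl]-2,8-dimethylchroman-6-yl]oxy}triisopropylsilane (fragment 1); 21 vinylboronic acid pinacol ester (fragment 2); 20 2-methylprop-1-en-1-yl trifluoromethanesulfonate (fragment 3)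
Product: 24 triisopropyl{[(2R)-2,8-dimethyl-2-[(3E,7E,9R)-4,8,12-trimethyl-9-(4,4,5,5-tetramethyl-1,3,2-dioxaborolan-2-yl)trideca-3,7,11-trien-1-yl]chroman-6-yl]oxy}silane, via alkenyllithium 22 (not isolated), via lithium bis(alkenyl)borate 23 (not isolated)
Conditions: 18, t-BuLi (2 equiv), Et2O, −78 °C; 21, −78 °C to rt; solvent exchange to THF; then 20, Pd(OAc)2 (3 mol%), (Sp,Sp)-MandyPhos = (Sp,Sp)-1,1'-bis[bis(4-methoxy-3,5-dimethylphenyl)phosphino]-2,2'-bis[(R)-α-(dimethylamino)benzyl]ferrocene (3.6 mol%), KOTf (2 equiv), THF, 60 °C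
Reagents that add atoms: none
Why: Iodine–lithium exchange with retention of alkene geometry and addition of 22 to the boron of 21 give borate 23; zerovalent palladium formed from Pd(OAc)2 and the ligand inserts into the C–O bond of 20, and the resulting cationic divalent alkenylpalladium binds the unsubstituted vinyl group of 23. The C8' alkenyl group then shifts from boron to C9' anti to palladium while the Pd–C10' bond forms, and reductive elimination makes C10'–C11' and returns zerovalent palladium. The closest known reaction type is the enantioselective conjunctive cross-coupling of bis(alkenyl)borates with alkenyl or aryl triflates to chiral allylic boronates; no ring is closed. The new C9' stereocentre is set by the ferrocenyl bisphosphine, which selects the face of the vinyl group that palladium takes, and the distant C2 centre should have no influence. The step needs chemoselectivity (palladium on the vinyl group, migration of the α-methylalkenyl group, no direct Suzuki–Miyaura transfer), which the different substitution of the two alkenyl groups and the wide-bite-angle ligand secure, and it needs a halide-free cationic palladium site, which KOTf provides by removing the iodide from the exchange as KI.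

Step 14
Reactants: 24 triisopropyl{[(2R)-2,8-dimethyl-2-[(3E,7E,9R)-4,8,12-trimethyl-9-(4,4,5,5-tetramethyl-1,3,2-dioxaborolan-2-yl)trideca-3,7,11-trien-1-yl]chroman-6-yl]oxy}silane
Product: 25 (3E,7E,9R)-1-[(2R)-2,8-dimethyl-6-(triisopropylsilyloxy)chroman-2-yl]-4,8,12-trimethyltrideca-3,7,11-trien-9-ol
Conditions: H2O2 (30% aq), NaOH (3 M aq), THF, 0 °C
Reagents that add atoms: hydrogen peroxide, OO
Why: Hydroperoxide adds to boron and C9' migrates from boron to oxygen with retention (stereospecific boronate oxidation), which should give the 9'R allylic alcohol without allylic shift; the electron-rich alkenes are inert to alkaline peroxide.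

Step 15
Reactants: 25 (3E,7E,9R)-1-[(2R)-2,8-dimethyl-6-(triisopropylsilyloxy)chroman-2-yl]-4,8,12-trimethyltrideca-3,7,11-trien-9-ol
Product: 26 sargachromanol C, (2R)-2-[(3E,7E,9R)-9-hydroxy-4,8,12-trimethyltrideca-3,7,11-trien-1-yl]-2,8-dimethylchroman-6-ol
Conditions: TBAF, THF, 0 °C
Reagents that add atoms: none
Why: Fluoride-induced cleavage of the aryl Si–O bond under near-neutral conditions frees the phenol and should leave the allylic alcohol and the three alkenes untouched.

**Compound list**

1 | 3-bromo-5-methylphenol | Cc1cc(O)cc(Br)c1 | starting material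
2 | (3-bromo-5-methylphenoxy)triisopropylsilane | Cc1cc(O[Si](C(C)C)(C(C)C)C(C)C)cc(Br)c1 | intermediate
3 | (3-iodo-5-methylphenoxy)triisopropylsilane | Cc1cc(O[Si](C(C)C)(C(C)C)C(C)C)cc(I)c1 | intermediate
4 | (4-bromo-3-iodo-5-methylphenoxy)triisopropylsilane | Cc1cc(O[Si](C(C)C)(C(C)C)C(C)C)cc(I)c1Br | intermediate
5 | (R)-linalool | CC(C)=CCC[C@@](C)(O)C=C | starting material
6 | (3S)-1-(9-borabicyclo[3.3.1]nonan-9-yl)-3,7-dimethyloct-6-en-3-ol (same spatial arrangement as 5; the descriptor changes because boron lowers the rank of the new branch) | CC(C)=CCC[C@@](C)(O)CCB1C2CCCC1CCC2 | intermediate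
7 | (3R)-1-[2-bromo-3-methyl-5-(triisopropylsilyloxy)phenyl]-3,7-dimethyloct-6-en-3-ol | CC(C)=CCC[C@@](C)(O)CCc1cc(O[Si](C(C)C)(C(C)C)C(C)C)cc(C)c1Br | intermediate
8 | triisopropyl{[(2R)-2,8-dimethyl-2-(4-methylpent-3-en-1-yl)chroman-6-yl]oxy}silane | CC(C)=CCC[C@]1(C)CCc2cc(O[Si](C(C)C)(C(C)C)C(C)C)cc(C)c2O1 | intermediate
9 | (2E)-5-[(2R)-2,8-dimethyl-6-(triisopropylsilyloxy)chroman-2-yl]-2-methylpent-2-en-1-ol | OC/C(C)=C/CC[C@]1(C)CCc2cc(O[Si](C(C)C)(C(C)C)C(C)C)cc(C)c2O1 | intermediate
10 | {[(2R)-2-[(3E)-5-bromo-4-methylpent-3-en-1-yl]-2,8-dimethylchroman-6-yl]oxy}triisopropylsilane | BrC/C(C)=C/CC[C@]1(C)CCc2cc(O[Si](C(C)C)(C(C)C)C(C)C)cc(C)c2O1 | intermediate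
11 | 1-(trimethylsilyl)propyne | CC#C[Si](C)(C)C | starting material
12 | [3-(trimethylsilyl)prop-2-yn-1-yl]lithium | [Li]CC#C[Si](C)(C)C | intermediate
13 | triisopropyl{[(2R)-2,8-dimethyl-2-[(3E)-4-methyl-8-(trimethylsilyl)oct-3-en-7-yn-1-yl]chroman-6-yl]oxy}silane | C[Si](C)(C)C#CCC/C(C)=C/CC[C@]1(C)CCc2cc(O[Si](C(C)C)(C(C)C)C(C)C)cc(C)c2O1 | intermediate
14 | triisopropyl{[(2R)-2,8-dimethyl-2-[(3E)-4-methyloct-3-en-7-yn-1-yl]chroman-6-yl]oxy}silane | C#CCC/C(C)=C/CC[C@]1(C)CCc2cc(O[Si](C(C)C)(C(C)C)C(C)C)cc(C)c2O1 | intermediate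
15 | lithium acetylide of 14 (lithium on the terminal alkyne carbon) | [Li]C#CCC/C(C)=C/CC[C@]1(C)CCc2cc(O[Si](C(C)C)(C(C)C)C(C)C)cc(C)c2O1 | intermediate
16 | triisopropyl{[(2R)-2,8-dimethyl-2-[(3E)-4-methylnon-3-en-7-yn-1-yl]chroman-6-yl]oxy}silane | CC#CCC/C(C)=C/CC[C@]1(C)CCc2cc(O[Si](C(C)C)(C(C)C)C(C)C)cc(C)c2O1 | intermediate
17 | (E)-alkenylzirconocene chloride from 16 (Cp2ZrCl on C8', cis to H on C7') | Cl[Zr](C3C=CC=C3)(C4C=CC=C4)/C(C)=C/CC/C(C)=C/CC[C@]1(C)CCc2cc(O[Si](C(C)C)(C(C)C)C(C)C)cc(C)c2O1 | intermediate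
18 | {[(2R)-2-[(3E,7E)-8-iodo-4-methylnona-3,7-dien-1-yl]-2,8-dimethylchroman-6-yl]oxy}triisopropylsilane (fragment 1) | I/C(C)=C/CC/C(C)=C/CC[C@]1(C)CCc2cc(O[Si](C(C)C)(C(C)C)C(C)C)cc(C)c2O1 | intermediate
19 | isobutyraldehyde | CC(C)C=O | starting material
20 | 2-methylprop-1-en-1-yl trifluoromethanesulfonate (fragment 3) | CC(C)=COS(=O)(=O)C(F)(F)F | intermediate
21 | vinylboronic acid pinacol ester (fragment 2) | C=CB1OC(C)(C)C(C)(C)O1 | starting material
22 | (E)-alkenyllithium from 18 (lithium in place of iodine) | [Li]/C(C)=C/CC/C(C)=C/CC[C@]1(C)CCc2cc(O[Si](C(C)C)(C(C)C)C(C)C)cc(C)c2O1 | intermediate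
23 | lithium (vinyl)(C8'-alkenyl)pinacolatoborate | [Li+].C=C[B-]1(OC(C)(C)C(C)(C)O1)/C(C)=C/CC/C(C)=C/CC[C@]2(C)CCc3cc(O[Si](C(C)C)(C(C)C)C(C)C)cc(C)c3O2 | intermediate
24 | triisopropyl{[(2R)-2,8-dimethyl-2-[(3E,7E,9R)-4,8,12-trimethyl-9-(4,4,5,5-tetramethyl-1,3,2-dioxaborolan-2-yl)trideca-3,7,11-trien-1-yl]chroman-6-yl]oxy}silane | CC(C)=CC[C@@H](B1OC(C)(C)C(C)(C)O1)/C(C)=C/CC/C(C)=C/CC[C@]2(C)CCc3cc(O[Si](C(C)C)(C(C)C)C(C)C)cc(C)c3O2 | intermediate
25 | (3E,7E,9R)-1-[(2R)-2,8-dimethyl-6-(triisopropylsilyloxy)chroman-2-yl]-4,8,12-trimethyltrideca-3,7,11-trien-9-ol | CC(C)=CC[C@@H](O)/C(C)=C/CC/C(C)=C/CC[C@]1(C)CCc2cc(O[Si](C(C)C)(C(C)C)C(C)C)cc(C)c2O1 | intermediate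
26 | sargachromanol C, (2R)-2-[(3E,7E,9R)-9-hydroxy-4,8,12-trimethyltrideca-3,7,11-trien-1-yl]-2,8-dimethylchroman-6-ol | CC(C)=CC[C@@H](O)/C(C)=C/CC/C(C)=C/CC[C@]1(C)CCc2cc(O)cc(C)c2O1 | target

**Step count and risks**

Total steps: 15. Longest linear sequence: 14 steps (steps 1–11 and 13–15, from 3-bromo-5-methylphenol); step 12 is a one-step side branch.

Steps most likely to fail:

1. Step 13. Iodide carried over from the exchange may block the cationic palladium site, the alkenyl group may transfer directly to palladium (Suzuki–Miyaura pathway) instead of migrating, β-hydride elimination may compete at C10', or the ligand may give poor facial selectivity at C9'. The fallback builds C9' by carbonyl addition at a stable, conjugated oxidation level. It sets out from 18: iodine–lithium exchange (t-BuLi, Et2O, −78 °C) and formylation with DMF should give the (2E,6E)-enal F1. Brown allylation with Ipc2B(allyl) made from (−)-α-pinene (the antipode expected to give 9'R), followed by oxidative work-up, should give the (R)-homoallylic alcohol F2. Cross-metathesis of the terminal alkene of F2 with 2-methyl-2-butene (second-generation Grubbs catalyst, CH2Cl2, 40 °C) converts the allyl group into the prenyl group and returns to the route at 25.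

2. Step 5. Oxidative addition into the electron-rich C–Br bond flanked by two alkyl groups may be slow, so that hydrodebromination or base-induced loss of the silyl ether overtakes ring closure. The fallback changes both the leaving group and the metal. It sets out from 7: copper-catalysed halogen exchange (NaI, CuI, trans-N,N'-dimethylcyclohexane-1,2-diamine, dioxane, 110 °C) gives the aryl iodide F3, and an Ullmann-type intramolecular O-arylation (CuI, 3,4,7,8-tetramethyl-1,10-phenanthroline, Cs2CO3, toluene, 110 °C) closes ring B and returns at 8, again without touching C2.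

3. Step 11. Zirconium may add to both alkyne carbons if equilibration is incomplete, or excess hydride may begin to add to the C3'=C4' alkene, giving regioisomeric or over-reduced iodides that are hard to separate. The fallback fixes the regiochemistry with the silyl group already present. It sets out from 13: trans-hydroalumination of the silylalkyne with i-Bu2AlH in heptane puts aluminium on the silicon-bearing carbon, and conversion to the alanate with MeLi followed by methylation with MeI gives the (E)-vinylsilane F4 (methyl cis to the chain). Iododesilylation with N-iodosuccinimide (MeCN/ClCH2CN, 0 °C), which proceeds with retention, returns at 18 and makes steps 9 and 10 unnecessary.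

**Further compounds**

F1 | step 13 | (2E,6E)-9-[(2R)-2,8-dimethyl-6-(triisopropylsilyloxy)chroman-2-yl]-2,6-dimethylnona-2,6-dienal | O=C/C(C)=C/CC/C(C)=C/CC[C@]1(C)CCc2cc(O[Si](C(C)C)(C(C)C)C(C)C)cc(C)c2O1
F2 | step 13 | (4R,5E,9E)-12-[(2R)-2,8-dimethyl-6-(triisopropylsilyloxy)chroman-2-yl]-5,9-dimethyldodeca-1,5,9-trien-4-ol | C=CC[C@@H](O)/C(C)=C/CC/C(C)=C/CC[C@]1(C)CCc2cc(O[Si](C(C)C)(C(C)C)C(C)C)cc(C)c2O1
F3 | step 5 | (3R)-1-[2-iodo-3-methyl-5-(triisopropylsilyloxy)phenyl]-3,7-dimethyloct-6-en-3-ol | CC(C)=CCC[C@@](C)(O)CCc1cc(O[Si](C(C)C)(C(C)C)C(C)C)cc(C)c1I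
F4 | step 11 | triisopropyl{[(2R)-2,8-dimethyl-2-[(3E,7E)-4-methyl-8-(trimethylsilyl)nona-3,7-dien-1-yl]chroman-6-yl]oxy}silane | C[Si](C)(C)/C(C)=C/CC/C(C)=C/CC[C@]1(C)CCc2cc(O[Si](C(C)C)(C(C)C)C(C)C)cc(C)c2O1
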